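## Retrosynthetic overview

- Rings: A = cyclohex-2-ene-1,4-dione, B = the CH=C(CH3)–CH2 bridge ring, C = five-membered ring, D = arene. Ring A is cut into a C(=O)–CH=CH three-carbon unit (a cyclopropenone ketal, reacting as its vinylcarbene) and a 1H-indene-1-carbonyl chloride. The two bonds made are the vinyl–acyl bond at the ring A ketone next to the aryl-bearing quaternary carbon, and the bond from the other ring A carbonyl carbon to the prenyl-bearing quaternary carbon.
- Enabling feature: the two adjacent quaternary carbons shared by rings A, B and C and the benzylic CH of ring C are the trace of an indene C2=C3 bond (C2 nucleophilic, C3 a benzylic cation stabilised by the ortho oxygen of ring D). The carbenium ion left by the three-carbon unit closes ring A at C2, and the C3 cation is closed onto a 1-silylallyl arm on C1 to give ring B, with the alkene position fixed by loss of silicon.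
- The aryl-bearing quaternary carbon (indene C1) and its arm come from one enantioselective ester-enolate Claisen rearrangement of a 3-silyl-2-methylallyl indene-3-carboxylate; the other two stereocentres follow from it.
- The indene comes from commercial 4,7-dimethoxy-1-indanone (rings D and C) by prenylation, reduction–dehydration and carboxylation of a symmetric indenyl anion.
- Ring order: D and C (bought) → A and B together (key step) → oxidative demethylation and quinone reduction to the hydroquinone.

Key step: step 10

Assumptions: the bromoborane enantiomer in step 6 is taken to be the one that delivers the drawn configuration of 11; the silyl-bearing side-chain carbon of the Claisen product and of the compounds made from it may be either epimer, since it becomes sp2 in step 10, and is left open in the SMILES.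

## Route

Step 1
Reactants: 1 4,7-dimethoxy-2,3-dihydro-1H-inden-1-one + 2 1-bromo-3-methylbut-2-ene
Product: 3 (±)-4,7-dimethoxy-2-(3-methylbut-2-en-1-yl)-2,3-dihydro-1H-inden-1-one
Conditions: LiN(i-Pr)2, THF, −78 °C; then 2, −78 → 0 °C
Reagents that add atoms: none
Why: Kinetic lithium enolate alkylation (SN2) at the only enolisable position of the indanone with an allylic bromide; the new stereocentre is irrelevant because it becomes sp2 in step 2.

Step 2
Reactants: 3
Product: 5 4,7-dimethoxy-2-(3-methylbut-2-en-1-yl)-1H-indene, via indanol 4 (not isolated)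
Conditions: NaBH4, MeOH, 0 °C; then p-TsOH·H2O (cat.), toluene, 60 °C
Reagents that add atoms: none
Why: Hydride reduction of the aryl ketone and acid-catalysed E1 dehydration of the benzylic alcohol (cation stabilised by the ortho methoxy group) should give the styrene-type indene, whose two double-bond tautomers are identical by symmetry.

Step 3
Reactants: 5
Product: 6 4,7-dimethoxy-2-(3-methylbut-2-en-1-yl)-1H-indene-3-carboxylic acid
Conditions: n-BuLi, THF, −78 °C; CO2; aq. NaOH, then HCl
Reagents that add atoms: carbon dioxide, O=C=O
Why: Deprotonation of the indene CH2 gives a symmetric indenyl anion, so carboxylation at either benzylic terminus gives the same acid, which tautomerises to the conjugated 3-carboxylic acid on basic work-up.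

Step 4
Reactants: 7 3-(trimethylsilyl)prop-2-yn-1-ol
Product: 8 (E)-2-methyl-3-(trimethylsilyl)prop-2-en-1-ol
Conditions: MeMgBr (3 equiv), CuI (10 mol %), THF, −10 → 23 °C; aq. NH4Cl
Reagents that add atoms: methylmagnesium bromide, C[Mg]Br
Why: Copper-catalysed anti-carbomagnesiation of a propargylic alcohol through the chelated alkenylmagnesium alkoxide puts methyl on C2 and, after protonation, silicon trans to CH2OH.

Step 5
Reactants: 6 + 8
Product: 9 (E)-2-methyl-3-(trimethylsilyl)prop-2-en-1-yl 4,7-dimethoxy-2-(3-methylbut-2-en-1-yl)-1H-indene-3-carboxylate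
Conditions: DCC, DMAP (cat.), CH2Cl2, 0 → 23 °C
Reagents that add atoms: none
Why: Steglich esterification of the conjugated acid with a primary allylic alcohol.

Step 6
Reactants: 9
Product: 11 (1R)-4,7-dimethoxy-2-(3-methylbut-2-en-1-yl)-1-[2-methyl-1-(trimethylsilyl)prop-2-en-1-yl]-1H-indene-1-carboxylic acid, via boron ketene acetal 10 (not isolated)
Conditions: trans-2-bromo-4,5-diphenyl-1,3-bis{[3,5-bis(trifluoromethyl)phenyl]sulfonyl}-1,3,2-diazaborolidine (1.3 equiv, the enantiomer that furnishes (1R)-11), Et3N, CH2Cl2, −78 → 23 °C; aq. work-up
Reagents that add atoms: none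
Why: Enantioselective ester-enolate Claisen rearrangement ([3,3]) of the boron ketene acetal formed by γ-deprotonation; the bond from indene C1 to the silyl-bearing vinyl carbon creates the quaternary centre (absolute configuration from the C2-symmetric diazaborolidine in a chair transition state) and the 1-silylallyl arm in the same event.

Step 7
Reactants: 11
Product: 12 (1S)-4,7-dimethoxy-2-(3-methylbut-2-en-1-yl)-1-[2-methyl-1-(trimethylsilyl)prop-2-en-1-yl]-1H-indene-1-carbonyl chloride (same spatial arrangement as 11; the descriptor changes by priority only)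
Conditions: 1-chloro-N,N,2-trimethylprop-1-en-1-amine, CH2Cl2, 0 → 23 °C
Reagents that add atoms: 1-chloro-N,N,2-trimethylprop-1-en-1-amine, CC(C)=C(Cl)N(C)C
Why: Neutral acid chloride formation from a hindered acid with an α-chloroenamine, which releases no HCl and so spares the allylsilane.

Step 8
Reactants: 13 1,3-dichloropropan-2-one + 14 2,2-dimethylpropane-1,3-diol
Product: 15 2,2-bis(chloromethyl)-5,5-dimethyl-1,3-dioxane
Conditions: p-TsOH (cat.), toluene, reflux, Dean–Stark
Reagents that add atoms: none
Why: Acid-catalysed ketalisation driven by azeotropic removal of water.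

Step 9
Reactants: 15
Product: 16 6,6-dimethyl-4,8-dioxaspiro[2.5]oct-1-ene (cyclopropenone ketal)
Conditions: NaNH2 (3 equiv), NH3 (l), −50 → −35 °C; NH4Cl
Reagents that add atoms: none
Why: Amide-induced 1,3-elimination to the chlorocyclopropane ketal followed by 1,2-elimination of HCl should give the cyclopropenone ketal.

Step 10
Reactants: 12 + 16
Product: 19 tetracyclic enedione bis(methyl ether) (rings A to D complete; S at the prenyl-bearing carbon; R at the aryl-bearing quaternary carbon; R at the benzylic CH), via dioxanylium chloride 17 (not isolated), via ketal 18 (not isolated)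
Conditions: 16 (3 equiv), 2,6-di-tert-butyl-4-methylpyridine (0.2 equiv), MeCN, 80 °C, sealed tube; then 3 M aq. HCl, THF, 40 °C
Reagents that add atoms: water, O
Why: Proposed new method: at 80 °C ketal 16 opens reversibly to its π-delocalised singlet vinylcarbene, whose nucleophilic carbene carbon should attack the acid chloride carbon of 12 (first bond, ring A ketone–CH=) just as it attacks electron-poor C=C and C=O partners in the known thermal [3+2] cycloadditions of cyclopropenone ketals; loss of chloride leaves the cis-acylvinyl dioxanylium ion 17, in which the former ketal carbon is now the electrophile. With no anion present to close a five-membered ring, this carbenium ion should add to C2 of the indene (second bond) in a 6-exo cation–olefin closure of ring A, the charge moving to benzylic C3 where the ortho methoxy group of ring D stabilises it; the closest known reaction types are alkoxycarbenium- and acylium-initiated olefin cyclisations. The C3 cation is then captured by the terminal CH2 of the allylsilane arm (six-membered closure of ring B, Hosomi–Sakurai-type termination), and loss of Me3SiCl places the double bond between the former silyl-bearing carbon and the methyl-bearing carbon whichever epimer of the arm is used. The prenyl-bearing quaternary centre is set because the three-atom tether on C1 can reach only the cis face of C2 (cis fusion of ring A to ring C), and the benzylic CH centre because the arm lies on the other face of C1 and can bond to C3 only on that face, so both follow from the C1 centre made in step 6. The step needs capture of the dioxanylium carbon by indene C2 rather than by chloride or the prenyl alkene, which the neopentyl-type ketal (no dealkylation by chloride) and the six-membered reach of C2 alone should secure; aqueous acid then hydrolyses ketal 18 in the same flask.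

Step 11
Reactants: 19
Product: 20 quinone–enedione (ring D of 19 as the p-benzoquinone; geometry at all three centres unchanged)
Conditions: (NH4)2Ce(NO3)6 (2.5 equiv), MeCN/H2O, 0 °C
Reagents that add atoms: water, O
Why: Oxidative demethylation of the 1,4-dimethoxyarene by two one-electron oxidations with tetravalent cerium and water as the oxygen source; the non-enolisable enedione and the trisubstituted alkenes should survive the brief treatment.

Step 12
Reactants: 20
Product: 21 target hydroquinone
Conditions: Na2S2O4, EtOAc/H2O, 0 °C, argon
Reagents that add atoms: none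
Why: Two-electron reduction of the p-benzoquinone to the aromatic hydroquinone by dithionite should be much faster than reduction of the non-aromatisable ring A enedione.

## Compound list

1 | 4,7-dimethoxy-2,3-dihydro-1H-inden-1-one | COc1ccc(OC)c2c1CCC2=O | starting material
2 | 1-bromo-3-methylbut-2-ene (prenyl bromide) | CC(C)=CCBr | starting material
3 | (±)-4,7-dimethoxy-2-(3-methylbut-2-en-1-yl)-2,3-dihydro-1H-inden-1-one | COc1ccc(OC)c2c1CC(CC=C(C)C)C2=O | intermediate
4 | 4,7-dimethoxy-2-(3-methylbut-2-en-1-yl)-2,3-dihydro-1H-inden-1-ol (diastereomer mixture, not isolated) | COc1ccc(OC)c2c1CC(CC=C(C)C)C2O | intermediate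
5 | 4,7-dimethoxy-2-(3-methylbut-2-en-1-yl)-1H-indene | COc1ccc(OC)c2c1CC(CC=C(C)C)=C2 | intermediate
6 | 4,7-dimethoxy-2-(3-methylbut-2-en-1-yl)-1H-indene-3-carboxylic acid | COc1ccc(OC)c2c1CC(CC=C(C)C)=C2C(=O)O | intermediate
7 | 3-(trimethylsilyl)prop-2-yn-1-ol | OCC#C[Si](C)(C)C | starting material
8 | (E)-2-methyl-3-(trimethylsilyl)prop-2-en-1-ol | OC/C(C)=C/[Si](C)(C)C | intermediate
9 | (E)-2-methyl-3-(trimethylsilyl)prop-2-en-1-yl 4,7-dimethoxy-2-(3-methylbut-2-en-1-yl)-1H-indene-3-carboxylate | COc1ccc(OC)c2c1CC(CC=C(C)C)=C2C(=O)OC/C(C)=C/[Si](C)(C)C | intermediate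
10 | boron ketene acetal of 9: 1-[alkoxy(boryloxy)methylidene]-1H-indene carrying the trans-diazaborolidine on oxygen (not isolated; diazaborolidine drawn without its configuration) | COc1ccc(OC)c2c1C=C(CC=C(C)C)C2=C(OC/C(C)=C/[Si](C)(C)C)OB1N(S(=O)(=O)c3cc(C(F)(F)F)cc(C(F)(F)F)c3)C(c3ccccc3)C(c3ccccc3)N1S(=O)(=O)c1cc(C(F)(F)F)cc(C(F)(F)F)c1 | intermediate
11 | (1R)-4,7-dimethoxy-2-(3-methylbut-2-en-1-yl)-1-[2-methyl-1-(trimethylsilyl)prop-2-en-1-yl]-1H-indene-1-carboxylic acid (side-chain silyl carbon: either epimer) | CC(C)=CCC1=Cc2c(OC)ccc(OC)c2[C@]1(C(=O)O)C([Si](C)(C)C)C(C)=C | intermediate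
12 | (1S)-4,7-dimethoxy-2-(3-methylbut-2-en-1-yl)-1-[2-methyl-1-(trimethylsilyl)prop-2-en-1-yl]-1H-indene-1-carbonyl chloride | CC(C)=CCC1=Cc2c(OC)ccc(OC)c2[C@]1(C(Cl)=O)C([Si](C)(C)C)C(C)=C | intermediate
13 | 1,3-dichloropropan-2-one | ClCC(=O)CCl | starting material
14 | 2,2-dimethylpropane-1,3-diol | OCC(C)(C)CO | starting material
15 | 2,2-bis(chloromethyl)-5,5-dimethyl-1,3-dioxane | ClCC1(CCl)OCC(C)(C)CO1 | intermediate
16 | 6,6-dimethyl-4,8-dioxaspiro[2.5]oct-1-ene | CC1(C)COC2(C=C2)OC1 | intermediate
17 | 2-[(Z)-3-oxo-3-(indenyl)prop-1-en-1-yl]-5,5-dimethyl-1,3-dioxan-2-ylium chloride, the indenyl group being that of 12 with R at C1 by priority (not isolated) | CC(C)=CCC1=Cc2c(OC)ccc(OC)c2[C@]1(C(=O)/C=C\C3=[O+]CC(C)(C)CO3)C([Si](C)(C)C)C(C)=C.[Cl-] | intermediate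
18 | tetracyclic enone ketal: as 19, but the ring A carbonyl next to the prenyl-bearing carbon is its spiro 5,5-dimethyl-1,3-dioxane ketal (not isolated) | CC(C)=CC[C@@]12C3(OCC(C)(C)CO3)C=CC(=O)[C@@]14C=C(C)C[C@@H]2c2c(OC)ccc(OC)c24 | intermediate
19 | tetracyclic enedione bis(methyl ether): 1,4-dimethoxybenzene (ring D) fused to cyclopentane ring C; ring A cyclohex-2-ene-1,4-dione on the two quaternary carbons; ring B CH=C(CH3)–CH2 bridge from the aryl-bearing quaternary carbon to the benzylic CH, anti to ring A; prenyl on the central quaternary carbon, cis to the bridge; S, R, R at the prenyl-bearing carbon, the aryl-bearing quaternary carbon and the benzylic CH | CC(C)=CC[C@@]12C(=O)C=CC(=O)[C@@]13C=C(C)C[C@@H]2c1c(OC)ccc(OC)c13 | intermediate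
20 | quinone–enedione: as 19 with ring D as the p-benzoquinone (the descriptor of the former aryl-bearing carbon becomes S by priority, geometry unchanged) | CC(C)=CC[C@@]12C(=O)C=CC(=O)[C@@]13C=C(C)C[C@@H]2C2=C3C(=O)C=CC2=O | intermediate
21 | target: as 19 with ring D as the free 1,4-dihydroxybenzene; S at the prenyl-bearing carbon, R at the aryl-bearing quaternary carbon, R at the benzylic CH | CC(C)=CC[C@@]12C(=O)C=CC(=O)[C@@]13C=C(C)C[C@@H]2c1c(O)ccc(O)c13 | target

## Step count and risks

Total steps: 12. Longest linear sequence: 9 steps (1, 2, 3, 5, 6, 7, 10, 11, 12).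

Steps most likely to fail:

- **Step 10 (proposed new method).** The vinylcarbene may fail to acylate the hindered acid chloride. The carbenium ion may also be held at the neighbouring ketone oxygen, or the allylsilane may attack at the acyl carbon, before ring A closes. The fallback sets out from 12 and returns at 19 with known reaction types. Sonogashira-type acylation of 12 with 3,3,3-triethoxyprop-1-yne (PdCl2(PPh3)2, CuI, Et3N, THF, 23 °C) gives ynone ortho ester F1. Semihydrogenation over Pd/CaCO3 poisoned with Pb(OAc)2 and quinoline (H2, EtOAc) gives (Z)-enone ortho ester F2. Me3SiOTf (cat.) with 2,6-di-tert-butylpyridine in CH2Cl2 at −78 °C ionises the ortho ester; the diethoxycarbenium ion should close rings A and B by alkoxycarbenium-initiated olefin cyclisation with allylsilane termination to diethyl ketal F3. 3 M HCl in THF then gives 19. This replaces the carbene bond formation but still relies on the same cation cyclisation.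

- **Step 6.** Enantioselectivity may erode because the boron ketene acetal can rearrange through either double-bond geometry, and the stabilised dienolate may rearrange slowly. The fallback sets out from 9 and returns at 11. An ordinary Ireland–Claisen rearrangement (LiN(i-Pr)2, Me3SiCl, THF, −78 → 23 °C; aq. HCl) through silyl ketene acetal F4 gives racemic acid F5. This is resolved by crystallisation of its salt with 1-phenylethylamine, salt F6 (the amine enantiomer being chosen by trial so that the salt of 11 is the less soluble one), and acidified to 11.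

- **Step 12.** Dithionite may also reduce the ring A enedione by conjugate reduction, and the hydroquinone may re-oxidise in air. The fallback sets out from 18 (isolated by leaving out the acid treatment in step 10) and returns at 21. Oxidation with (NH4)2Ce(NO3)6 gives quinone ketal F7. Na2S2O4 reduces it to hydroquinone ketal F8 while ring A is only an enone ketal. The ketal is hydrolysed last (3 M HCl, THF, 40 °C, argon) to 21.

Further compounds

F1 | step 10 | ynone ortho ester: 1-(4,4,4-triethoxybut-2-ynoyl) analogue of 12 | CC(C)=CCC1=Cc2c(OC)ccc(OC)c2[C@]1(C(=O)C#CC(OCC)(OCC)OCC)C([Si](C)(C)C)C(C)=C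
F2 | step 10 | (Z)-enone ortho ester: 1-[(Z)-4,4,4-triethoxybut-2-enoyl] analogue of 12 | CC(C)=CCC1=Cc2c(OC)ccc(OC)c2[C@]1(C(=O)/C=C\C(OCC)(OCC)OCC)C([Si](C)(C)C)C(C)=C
F3 | step 10 | diethyl ketal of 19 at the ring A carbonyl next to the prenyl-bearing carbon | CC(C)=CC[C@@]12C(OCC)(OCC)C=CC(=O)[C@@]13C=C(C)C[C@@H]2c1c(OC)ccc(OC)c13
F4 | step 6 | trimethylsilyl ketene acetal of 9 | COc1ccc(OC)c2c1C=C(CC=C(C)C)C2=C(OC/C(C)=C/[Si](C)(C)C)O[Si](C)(C)C
F5 | step 6 | racemic 4,7-dimethoxy-2-(3-methylbut-2-en-1-yl)-1-[2-methyl-1-(trimethylsilyl)prop-2-en-1-yl]-1H-indene-1-carboxylic acid | CC(C)=CCC1=Cc2c(OC)ccc(OC)c2C1(C(=O)O)C([Si](C)(C)C)C(C)=C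
F6 | step 6 | 1-phenylethylammonium salt of 11 (one enantiomer of the amine, drawn without its configuration) | CC(C)=CCC1=Cc2c(OC)ccc(OC)c2[C@]1(C(=O)[O-])C([Si](C)(C)C)C(C)=C.CC([NH3+])c1ccccc1
F7 | step 12 | quinone ketal: 18 with ring D as the p-benzoquinone | CC(C)=CC[C@@]12C3(OCC(C)(C)CO3)C=CC(=O)[C@@]14C=C(C)C[C@@H]2C2=C4C(=O)C=CC2=O
F8 | step 12 | hydroquinone ketal: 18 with ring D as the free 1,4-dihydroxybenzene | CC(C)=CC[C@@]12C3(OCC(C)(C)CO3)C=CC(=O)[C@@]14C=C(C)C[C@@H]2c2c(O)ccc(O)c24
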